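Compound numbers are those used in the steps and in the list after them.

## Analysis of the target

The target is (3R,5S)-1-(4-hydroxy-3-methoxyphenyl)tetradecane-3,5-diol, a [10]-gingerdiol: an unbranched C14 chain with a guaiacyl ring on C1, secondary hydroxyls on C3 and C5 and an unfunctionalised nonyl tail (C6–C14), the arene being its only ring. The two stereocentres are 1,3-related and syn, and neither the C4 methylene between them nor the flexible chain gives a built-in bias, so the relationship must be imposed by a reagent or a temporary template. The sensitive groups are a free, easily oxidised phenol on an electron-rich ring and the 1,3-diol, which argues for carrying the phenol masked and finishing with a reductive step. The difficulty is economy more than reactivity: three featureless segments (aryl–C1, C2–C5, C6–C14) must be joined and a syn-1,3-diol set in absolute terms without a long series of protecting-group and redox operations. The strategy rests on C1 being a benzylic methylene on an alkoxy-substituted ring that lies five bonds from O5, so that C1–C2–C3–C4–C5–O5 can be closed to a tetrahydropyran through a C1–O5 bond. That bond is benzylic to a donor-substituted arene, so C1 can be oxidised to a stabilised cation while tied to O5, and the same bond can later be cut reductively. In this ring C3 is the 4-position, so the open-chain 1,3-problem becomes facial selectivity on a chair.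

## Retrosynthetic reasoning

**C1–O5 (reconnection).** Target 15 is read as the ring-opened form of tetrahydropyranol 14, in which O5 is bonded to benzylic C1 and the phenol carries a benzyl group. No carbon–carbon bond is cut; what is gained is a six-membered template that fixes C3 relative to C5. The forward step must cleave, by hydrogenolysis, only the C1–O5 bond and the phenolic O-benzyl bond. C3–O and C5–O are not benzylic and should remain. Simple 2-aryl tetrahydropyrans are not reliably opened under the mild conditions that remove a phenolic benzyl group. The step is therefore planned under acidic, more forcing conditions and counts on the extra activation by the para-hydroxy, meta-methoxy ring.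

**C3–H.** The C3 carbinol of 14 is taken back to ketone 13. With aryl and nonyl both equatorial the chair is locked. A bulky hydride approaching from the equatorial side should give the axial alcohol, which is the one syn to O5 after ring opening. C3 is thus set by relay from C5 through C1, without a chiral reagent.

**C1–C2 (key disconnection).** Ketone 13 is cut between C1 and C2. C1 is the carbon of benzylic oxocarbenium ion 11 and C2 is the nucleophilic terminus of an enol derivative of the C3 carbonyl. This leads to enol acetate 10, an open-chain benzylic ether of the C5 alcohol; ring closure passes through cation 12. The cut is made here and not at C1–O5 (an oxa-conjugate addition) for two reasons. The whole aryl unit can then enter as a simple benzyl-type ether by C–O bond formation. The cation can also be generated from that ether by hydride abstraction with a quinone oxidant, with no prior functional group at C1. The forward reaction must oxidise only the ring-activated benzylic C–H of 10 and close the ring 2,6-cis.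

**C3–O of the enol acetate.** Enol acetate 10 has a terminal C2=C3 double bond, so it is taken back to terminal alkyne 9. A ruthenium-catalysed Markovnikov addition of a carboxylic acid O–H across the triple bond must place the acetoxy group on the internal carbon.

**O5–CH2Ar.** The ether bond of 9 is cut to homopropargylic alcohol 6 and benzylic chloride 8, which is made from catalogue alcohol 7. A Williamson reaction suffices and leaves the C5–O bond of 6 intact, so the configuration is carried over.

**C3–C4 and C6–C7.** Alcohol 6 is cut at C3–C4 to acetylide 4 and terminal epoxide 5, opened at its CH2. Epoxide 5 is cut at C6–C7 to Grignard reagent 2 and the chiral-pool C3 epoxide 1, by way of chlorohydrin 3. C4, C5, C6 and O5 all come from 1, whose stereocentre becomes C5 and is never a reacting centre. Epoxide 5 could also come from resolution of its racemate, but building it from 1 discards no material. Chlorohydrin 3 is taken to 6 in one operation, with 5 forming in the flask.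

## Alternatives that were turned down

Alternative 1: enzymatic Baeyer–Villiger desymmetrisation of a meso ketone.
- Disconnection: the C2–C7 segment with both carbinols is taken from the symmetrical ketone A2, which is cis-3,5-bis(tert-butyldimethylsilyloxy)cyclohexanone.
- Key step: a monooxygenase inserts oxygen on one of the two enantiotopic sides of the carbonyl of ketone A2 and gives the seven-membered lactone A1, with both carbinol centres as in the target.
- For it: both stereocentres and their syn relation come from one catalytic step on an achiral substrate, and the relative configuration is guaranteed by the cis ring. On this point it is stronger than the chosen route, which buys its chirality.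
- Against it: lactone A1 holds only six of the fourteen chain carbons, and both ends are at the wrong oxidation level. The acyl end must be extended by seven carbons and then fully deoxygenated at C7. The CH2–O end must become a C–C bond to the benzylic carbon. Two silyl ethers must be carried and removed. This should take well over ten steps. The bulky bis-silyloxy ketone A2 is also far from the small cyclohexanones such enzymes usually accept.
- Comparison: the chosen route offers a chain assembled at the correct oxidation level by three simple C–C bond formations, no protecting group on either diol oxygen, and eight steps in all.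

Alternative 2: aldolase double aldol to a syn-diol lactol.
- Disconnection: C3–C4 and C5–C6, two aldol bonds.
- Key step: the aldolase DERA adds two molecules of acetaldehyde A5 in sequence to the aldehyde A4, which is 3-(4-hydroxy-3-methoxyphenyl)propanal, and the product closes to lactol A3. A Wittig extension of lactol A3 by seven carbons and hydrogenation would finish the target.
- For it: it is clearly shorter (about four steps) and free of protecting groups. The enzyme's usual facial preference, the one exploited for statin side-chain lactols, translates into (3R,5S) here. On step economy it is stronger than the chosen route.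
- Against it: aldehyde A4 is a hydrophobic, unsubstituted aliphatic aldehyde with a large aryl group, which is a poor acceptor for this enzyme. Acetaldehyde A5 is itself an acceptor, so its self-addition competes, and it deactivates the enzyme. The second addition must outrun release of the mono-adduct. Whether an enzyme variant accepts A4 with full selectivity cannot be argued from structure.
- Comparison: the chosen strategy offers predictability. Every step is substrate-controlled small-molecule chemistry, the stereochemical outcome follows from a chair model, and the cyclisation type is established for electron-rich benzylic ethers with alkyl side chains.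

Alternative 3: rhenium-catalysed allylic transposition trapped as a benzylidene acetal.
- Disconnection: the C5–O bond is formed by 1,3-shift of an allylic hydroxyl from C7. The precursor is the ene-diol A7, which is (3R,5E)-1-[4-(benzyloxy)-3-methoxyphenyl]tetradec-5-ene-3,7-diol with C7 unresolved.
- Key step: a rhenium(VII) oxo catalyst equilibrates the allylic alcohol of A7 between C7 and C5, and acetal exchange with benzaldehyde dimethyl acetal A8 captures the C3/C5 diol as the all-equatorial 1,3-dioxane A6. One hydrogenation then saturates the alkene and removes the acetal and the benzyl ether.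
- For it: the C7 centre need not be controlled, the stereochemistry at C5 is self-correcting under thermodynamic control, the assembly is convergent, and the end game is a single global hydrogenation. The step count is equal to or lower than that of the chosen route.
- Against it: C3 of ene-diol A7 must first be set by an asymmetric allylation with a chiral reagent or catalyst. The cross-metathesis that builds A7 joins an allylic and a homoallylic alcohol, with E/Z and homodimer issues. The outcome at C5 depends on complete equilibration, whose only driving force is the acetal formed from A8. A strongly Lewis-acidic rhenium species must also tolerate the electron-rich arene.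
- Comparison: the chosen route sets C1, and through it C3, under kinetic control in a closed chair transition state. Its single stereocentre comes from an inexpensive chiral-pool epoxide, and it needs neither an asymmetric reagent nor a metathesis.

Key step: step 6

Remark: 1, 2, 4 and 7 are taken as purchased compounds; 4 is used as its ethylenediamine complex.

## Route

Step 1
Reactants: 1 (S)-epichlorohydrin; 2 n-octylmagnesium bromide
Product: 3 (S)-1-chloroundecan-2-ol
Conditions: CuI (10 mol %), THF, −40 → 0 °C; then H2O
Reagents that add atoms: none
Why: Copper-catalysed Grignard opening of the epoxide at its unsubstituted carbon (SN2) forms C6–C7 and leaves the chloromethyl group and the stereocentre untouched, so the configuration of 1 is carried into 3 (future C5); low temperature suppresses direct displacement of chloride, which would give the opposite sense.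

Step 2
Reactants: 3 (S)-1-chloroundecan-2-ol; 4 lithium acetylide–ethylenediamine complex
Product: 6 (S)-tridec-1-yn-4-ol, via (S)-2-nonyloxirane 5 (not isolated)
Conditions: 4 (3 equiv), DMSO, 0 °C → rt; then H2O
Reagents that add atoms: none
Why: One equivalent of acetylide deprotonates the hydroxyl, the alkoxide closes to the terminal epoxide 5 by intramolecular Williamson displacement of chloride, and a second equivalent opens 5 at its CH2 by SN2 attack (C3–C4 bond). The carbinol carbon is not a reacting centre in either event, and direct displacement of chloride by acetylide would give the same product.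

Step 3
Reactants: 7 [4-(benzyloxy)-3-methoxyphenyl]methanol
Product: 8 1-(benzyloxy)-4-(chloromethyl)-2-methoxybenzene
Conditions: SOCl2, CH2Cl2, 0 °C → rt; used crude
Reagents that add atoms: thionyl chloride, O=S(Cl)Cl
Why: Chlorination of an electron-rich benzylic alcohol through its chlorosulfite is fast and clean; the chloride solvolyses easily and is therefore not stored.

Step 4
Reactants: 6 (S)-tridec-1-yn-4-ol; 8 1-(benzyloxy)-4-(chloromethyl)-2-methoxybenzene
Product: 9 (S)-1-(benzyloxy)-2-methoxy-4-[(tridec-1-yn-4-yloxy)methyl]benzene
Conditions: NaH, THF–DMF, 0 °C; then 8, Bu4NI (cat.), rt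
Reagents that add atoms: none
Why: Williamson ether synthesis of the sodium alkoxide of 6 with an activated benzylic chloride under iodide catalysis; the O–H is deprotonated much faster than the alkyne C–H, and the C–O bond at the stereocentre is not broken, so the configuration is retained.

Step 5
Reactants: 9 (S)-1-(benzyloxy)-2-methoxy-4-[(tridec-1-yn-4-yloxy)methyl]benzene
Product: 10 (S)-4-{[4-(benzyloxy)-3-methoxyphenyl]methoxy}tridec-1-en-2-yl acetate
Conditions: AcOH, [RuCl2(p-cymene)]2 (cat.), P(2-furyl)3 (cat.), Na2CO3 (cat.), toluene, 80 °C
Reagents that add atoms: acetic acid, CC(=O)O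
Why: Ruthenium-catalysed Markovnikov addition of a carboxylic acid to a terminal alkyne gives the 1-alken-2-yl ester; the carbonate buffer keeps the medium mild enough for the acid-labile dialkoxybenzyl ether, and no stereocentre is touched.

Step 6
Reactants: 10 (S)-4-{[4-(benzyloxy)-3-methoxyphenyl]methoxy}tridec-1-en-2-yl acetate
Product: 13 (2S,6S)-2-[4-(benzyloxy)-3-methoxyphenyl]-6-nonyloxan-4-one, via (E)-oxocarbenium ion 11 (not isolated), via ring-closed acetoxycarbenium ion 12 (not isolated)
Conditions: DDQ (2 equiv), 2,6-dichloropyridine (4 equiv), 4 Å MS, (CH2Cl)2, 0 °C → rt; aq. NaHCO3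
Reagents that add atoms: none
Why: DDQ forms a charge-transfer complex with the dialkoxyarene of 10, takes an electron and then the benzylic hydrogen (net hydride abstraction) and so gives the aryl- and oxygen-stabilised (E)-oxocarbenium ion 11. The terminal CH2 of the enol acetate adds to the cationic carbon and forms C1–C2 in a 6-endo-trig closure of Prins type to give cation 12, whose acetyl group is taken up by the hydroquinone anion or the pyridine base and hydrolysed at the aqueous work-up, which leaves ketone 13. The closest known reaction type is the DDQ-mediated oxidative cyclisation of p-methoxybenzyl-type ethers bearing enol acetate nucleophiles to 2,6-cis-tetrahydropyran-4-ones, applied here to a 4-benzyloxy-3-methoxybenzyl ether. The new stereocentre (ring C2, C1 of the target) is controlled by the C5 centre through a chair transition state in which the nonyl group and the aryl group of the (E)-oxocarbenium ion are both equatorial, so the 2,6-cis (2S,6S) ring should form. The step needs oxidation of the ring-activated benzylic C–H only: the 3,4-dialkoxyarene is the one easily oxidised π-system, and only the cation at its own benzylic carbon is stabilised by both the para oxygen and the ether oxygen, whereas the phenolic PhCH2–O group sits on an unactivated phenyl ring. Molecular sieves exclude water, which would hydrolyse 11 to aldehyde and alcohol, and 2,6-dichloropyridine buffers the acid that would cleave the enol acetate. A second oxidation of 13 should be slow because its remaining benzylic C–H is deactivated inductively by the ring ketone.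

Step 7
Reactants: 13 (2S,6S)-2-[4-(benzyloxy)-3-methoxyphenyl]-6-nonyloxan-4-one
Product: 14 (2S,4S,6S)-2-[4-(benzyloxy)-3-methoxyphenyl]-6-nonyloxan-4-ol (4-OH axial, trans to both ring substituents)
Conditions: L-Selectride, THF, −78 °C; then H2O
Reagents that add atoms: none
Why: Diastereoselective ketone reduction with a bulky trialkylborohydride: in the chair with aryl and nonyl equatorial, the axial trajectory is blocked by the axial hydrogens at C2 and C6, so hydride should arrive equatorially and give the axial alcohol, which corresponds to (3R) in the open chain, syn to O5.

Step 8
Reactants: 14 (2S,4S,6S)-2-[4-(benzyloxy)-3-methoxyphenyl]-6-nonyloxan-4-ol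
Product: 15 (3R,5S)-1-(4-hydroxy-3-methoxyphenyl)tetradecane-3,5-diol
Conditions: H2 (4 atm), Pd(OH)2/C, EtOH–AcOH, rt
Reagents that add atoms: none
Why: Catalytic hydrogenolysis removes the phenolic benzyl group quickly and then cleaves the ring C1–O bond, a benzylic ether on a para-hydroxy, meta-methoxy arene, under acid-promoted conditions of the kind that open guaiacyl-substituted cyclic benzylic ethers. C1 becomes a methylene, and the non-benzylic C3–O and C5–O bonds and their configurations are not affected.

## Compound list

1 | (S)-epichlorohydrin, (S)-2-(chloromethyl)oxirane | ClC[C@@H]1CO1 | starting material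
2 | n-octylmagnesium bromide | CCCCCCCC[Mg]Br | starting material
3 | (S)-1-chloroundecan-2-ol | CCCCCCCCC[C@H](O)CCl | intermediate
4 | lithium acetylide–ethylenediamine complex | [Li]C#C.NCCN | starting material
5 | (S)-2-nonyloxirane | CCCCCCCCC[C@H]1CO1 | intermediate (not isolated)
6 | (S)-tridec-1-yn-4-ol | CCCCCCCCC[C@H](O)CC#C | intermediate
7 | [4-(benzyloxy)-3-methoxyphenyl]methanol | COc1cc(CO)ccc1OCc1ccccc1 | starting material
8 | 1-(benzyloxy)-4-(chloromethyl)-2-methoxybenzene | COc1cc(CCl)ccc1OCc1ccccc1 | intermediate
9 | (S)-1-(benzyloxy)-2-methoxy-4-[(tridec-1-yn-4-yloxy)methyl]benzene | CCCCCCCCC[C@H](OCc1ccc(OCc2ccccc2)c(OC)c1)CC#C | intermediate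
10 | (S)-4-{[4-(benzyloxy)-3-methoxyphenyl]methoxy}tridec-1-en-2-yl acetate | CCCCCCCCC[C@H](OCc1ccc(OCc2ccccc2)c(OC)c1)CC(=C)OC(C)=O | intermediate
11 | (E)-oxocarbenium ion, [(4S)-2-acetoxytridec-1-en-4-yl]{[4-(benzyloxy)-3-methoxyphenyl]methylidene}oxonium | CCCCCCCCC[C@H](/[O+]=C/c1ccc(OCc2ccccc2)c(OC)c1)CC(=C)OC(C)=O | intermediate (not isolated)
12 | ring-closed acetoxycarbenium ion, O-acetyl oxocarbenium ion of 13 | CCCCCCCCC[C@H]1CC(=[O+]C(C)=O)C[C@@H](c2ccc(OCc3ccccc3)c(OC)c2)O1 | intermediate (not isolated)
13 | (2S,6S)-2-[4-(benzyloxy)-3-methoxyphenyl]-6-nonyloxan-4-one (2,6-cis) | CCCCCCCCC[C@H]1CC(=O)C[C@@H](c2ccc(OCc3ccccc3)c(OC)c2)O1 | intermediate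
14 | (2S,4S,6S)-2-[4-(benzyloxy)-3-methoxyphenyl]-6-nonyloxan-4-ol (2,6-cis, 4-OH trans and axial) | CCCCCCCCC[C@H]1C[C@H](O)C[C@@H](c2ccc(OCc3ccccc3)c(OC)c2)O1 | intermediate
15 | (3R,5S)-1-(4-hydroxy-3-methoxyphenyl)tetradecane-3,5-diol | CCCCCCCCC[C@H](O)C[C@H](O)CCc1ccc(O)c(OC)c1 | target

## Step count and least certain steps

Total: 8 steps. Longest linear sequence: 7 steps (steps 1, 2, 4, 5, 6, 7, 8 from 1); step 3 is a one-step side branch.

**Step 6 (key step).**
- What may go wrong: hydrolytic interception of the oxocarbenium ion by traces of water (the ordinary oxidative debenzylation pathway); slow ring closure because the doubly donor-stabilised cation is a weak electrophile for the weakly nucleophilic enol acetate; further oxidation at the remaining benzylic C–H of the product.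
- Fallback (ring closure through C–O instead of C–C): it sets out from 6 and 7 and returns at 13. Alkyne 6 is hydrated (cat. Au(I) or Hg(II), aqueous MeOH) to (S)-4-hydroxytridecan-2-one F1. Alcohol 7 is oxidised with MnO2 to 4-(benzyloxy)-3-methoxybenzaldehyde F2. The kinetic dianion of F1 (LDA, 2.2 equiv, THF, −78 °C) is added to F2 to give (5S)-1-[4-(benzyloxy)-3-methoxyphenyl]-1,5-dihydroxytetradecan-3-one F3 as C1 epimers. Catalytic acid (TsOH, CH2Cl2) should dehydrate the electron-rich benzylic alcohol to (S,E)-1-[4-(benzyloxy)-3-methoxyphenyl]-5-hydroxytetradec-1-en-3-one F4. F4 closes by reversible 6-endo oxa-Michael addition to the thermodynamically preferred 2,6-cis ketone 13.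

**Step 8.**
- What may go wrong: debenzylation of the phenol is fast, but cleavage of the cyclic benzylic C–O bond may stall, since 2-aryl tetrahydropyrans are poor substrates for C–O hydrogenolysis. More forcing conditions risk saturation of the arene.
- Fallback (ionic instead of catalytic C–O cleavage): it sets out from 14 and returns at 15. Et3SiH with BF3·OEt2 in CH2Cl2 at −20 °C ionises the C1–O bond, assisted by the para-alkoxy group, and delivers hydride to C1. This gives (3R,5S)-1-[4-(benzyloxy)-3-methoxyphenyl]tetradecane-3,5-diol F5. Mild hydrogenation (H2, 1 atm, Pd/C, EtOH) then removes the benzyl group to give 15. Any styrene formed by proton loss from the benzylic cation would be saturated to the same product in that hydrogenation.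

**Step 5.**
- What may go wrong: loss of regiocontrol (anti-Markovnikov enol esters) or acid-induced solvolysis of the dialkoxybenzyl ether at 80 °C.
- Fallback (enolate acylation instead of alkyne addition): it sets out from 9 and returns at 10. Gold(I)-catalysed hydration of the alkyne under neutral conditions gives (S)-4-{[4-(benzyloxy)-3-methoxyphenyl]methoxy}tridecan-2-one F6. Kinetic deprotonation at the methyl group (LDA, THF, −78 °C) and O-acetylation of the enolate with Ac2O give 10.

**Step 4.**
- What may go wrong: decomposition of the reactive benzylic chloride before it is consumed, or C-alkylation after deprotonation of the alkyne.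
- Fallback (acid-catalysed instead of basic etherification): it sets out from 7 and 6 and returns at 9. Alcohol 7 is converted with Cl3CCN and catalytic DBU into 4-(benzyloxy)-3-methoxybenzyl 2,2,2-trichloroacetimidate F7. F7 alkylates 6 under catalytic acid (La(OTf)3 or CSA, CH2Cl2) to give 9.

**Step 7.**
- What may go wrong: incomplete facial selectivity, or base-induced retro-oxa-Michael opening of the β-alkoxy ketone.
- Fallback (small hydride, then inversion): it sets out from 13 and returns at 14. NaBH4 in MeOH attacks axially and gives the equatorial alcohol (2S,4R,6S)-2-[4-(benzyloxy)-3-methoxyphenyl]-6-nonyloxan-4-ol F8. Mitsunobu inversion with 4-nitrobenzoic acid (PPh3, DIAD) gives the axial ester (2S,4S,6S)-2-[4-(benzyloxy)-3-methoxyphenyl]-6-nonyloxan-4-yl 4-nitrobenzoate F9. Methanolysis (K2CO3, MeOH) gives 14.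

## Further compounds

F1 | step 6 | (S)-4-hydroxytridecan-2-one | CCCCCCCCC[C@H](O)CC(C)=O
F2 | step 6 | 4-(benzyloxy)-3-methoxybenzaldehyde | COc1cc(C=O)ccc1OCc1ccccc1
F3 | step 6 | (5S)-1-[4-(benzyloxy)-3-methoxyphenyl]-1,5-dihydroxytetradecan-3-one (C1 epimers) | CCCCCCCCC[C@H](O)CC(=O)CC(O)c1ccc(OCc2ccccc2)c(OC)c1
F4 | step 6 | (S,E)-1-[4-(benzyloxy)-3-methoxyphenyl]-5-hydroxytetradec-1-en-3-one | CCCCCCCCC[C@H](O)CC(=O)/C=C/c1ccc(OCc2ccccc2)c(OC)c1
F5 | step 8 | (3R,5S)-1-[4-(benzyloxy)-3-methoxyphenyl]tetradecane-3,5-diol | CCCCCCCCC[C@H](O)C[C@H](O)CCc1ccc(OCc2ccccc2)c(OC)c1
F6 | step 5 | (S)-4-{[4-(benzyloxy)-3-methoxyphenyl]methoxy}tridecan-2-one | CCCCCCCCC[C@H](OCc1ccc(OCc2ccccc2)c(OC)c1)CC(C)=O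
F7 | step 4 | 4-(benzyloxy)-3-methoxybenzyl 2,2,2-trichloroacetimidate | COc1cc(COC(=N)C(Cl)(Cl)Cl)ccc1OCc1ccccc1
F8 | step 7 | (2S,4R,6S)-2-[4-(benzyloxy)-3-methoxyphenyl]-6-nonyloxan-4-ol (all-cis) | CCCCCCCCC[C@H]1C[C@@H](O)C[C@@H](c2ccc(OCc3ccccc3)c(OC)c2)O1
F9 | step 7 | (2S,4S,6S)-2-[4-(benzyloxy)-3-methoxyphenyl]-6-nonyloxan-4-yl 4-nitrobenzoate | CCCCCCCCC[C@H]1C[C@H](OC(=O)c2ccc(cc2)[N+](=O)[O-])C[C@@H](c2ccc(OCc3ccccc3)c(OC)c2)O1
A1 | alternative 1 | (4R,6S)-4,6-bis(tert-butyldimethylsilyloxy)oxepan-2-one (cis) | O=C1C[C@H](O[Si](C)(C)C(C)(C)C)C[C@H](O[Si](C)(C)C(C)(C)C)CO1
A2 | alternative 1 | cis-3,5-bis(tert-butyldimethylsilyloxy)cyclohexan-1-one (meso) | O=C1C[C@H](O[Si](C)(C)C(C)(C)C)C[C@H](O[Si](C)(C)C(C)(C)C)C1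
A3 | alternative 2 | (4R,6R)-6-[2-(4-hydroxy-3-methoxyphenyl)ethyl]oxane-2,4-diol (anomeric mixture) | OC1C[C@H](O)C[C@@H](CCc2ccc(O)c(OC)c2)O1
A4 | alternative 2 | 3-(4-hydroxy-3-methoxyphenyl)propanal | O=CCCc1ccc(O)c(OC)c1
A5 | alternative 2 | acetaldehyde | CC=O
A6 | alternative 3 | (2R,4R,6R)-4-{2-[4-(benzyloxy)-3-methoxyphenyl]ethyl}-6-[(E)-non-1-en-1-yl]-2-phenyl-1,3-dioxane (all-cis) | CCCCCCC/C=C/[C@H]1C[C@@H](CCc2ccc(OCc3ccccc3)c(OC)c2)O[C@@H](c2ccccc2)O1
A7 | alternative 3 | (3R,5E)-1-[4-(benzyloxy)-3-methoxyphenyl]tetradec-5-ene-3,7-diol (C7 epimers) | CCCCCCCC(O)/C=C/C[C@H](O)CCc1ccc(OCc2ccccc2)c(OC)c1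
A8 | alternative 3 | benzaldehyde dimethyl acetal | COC(OC)c1ccccc1
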